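At early times the eta run holds 5.3% target against 0.6% over-reaction product at 0.333 h, and by 2.50 h it holds 13.5% against 13.6%.

| setting | eta | theta | gamma | Thursday's | Monday's | Friday's | Sunday's |
|---|---|---|---|---|---|---|---|
| substrate | 0.13 M | 0.13 M | 0.13 M | 0.13 M | 0.13 M | 0.13 M | 0.13 M |
| coupling partner | 1 equiv | 0.67 equiv | 1.5 equiv | 1.00 equiv | 1.00 equiv | 1.00 equiv (fed, over 3.20 h) | 1.00 equiv |
| free catalyst | 0.2 mol% | 0.2 mol% | 0.2 mol% | 0.2 mol% | 0.2 mol% | 0.2 mol% | 0.2 mol% |
| remark | run made earlier | run made earlier | run made earlier | plug flow through a tube for 4.0 h, no back-mixing | a closed flask charged with all of it at once and left for 4.0 h | a stirred flask in which coupling partner is dosed at a steady rate over 3.20 h without added volume, worked up at 4.0 h | one stirred flow tank at steady state, fed with the mixture as stated, mean residence time 4.0 h |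
| time |  |  |  | 4.0 h | 4.0 h | 4.0 h |  |

- eta (time / h: target / %, over-reaction product / %, substrate / %): 0.333: 5.3, 0.6, 94.9; 0.833: 8.4, 2.4, 87.5; 1.50: 11.3, 7.3, 81.3; 2.50: 13.5, 13.6, 72.6
- theta (time / h: target / %, over-reaction product / %, substrate / %): 0.667: 7.2, 1.6, 92.1; 1.33: 10.7, 4.8, 84.3; 2.00: 11.9, 10.0, 78.2; 2.50: 11.8, 13.0, 73.9
- gamma (time / h: target / %, over-reaction product / %, substrate / %): 0.333: 4.9, 0.4, 93.9; 0.833: 8.8, 3.1, 88.6; 1.50: 12.0, 7.3, 80.9; 2.50: 13.9, 14.3, 71.4

(each reading ± 0.5 percentage points)

- the stated concentrations are those of everything mixed, before any reaction; amounts are the same in each set-up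
- the numbers in the tables scatter by 0.5 percentage points (one standard deviation)
- the feed brings no volume worth counting
- the earlier runs were made in a closed, stirred flask

- the set-up with the highest share of target in all that became target or over-reaction product, at the outlet or at the end ("none" if the first two lie within 2 percentage points) (Thursday's / Monday's / Friday's / Sunday's / none)
- share of target in all that became target or over-reaction product, at the outlet or at the end, Thursday's
- share of target in all that became target or over-reaction product, at the outlet or at the end, Monday's
- share of target in all that became target or over-reaction product, at the outlet or at the end, Friday's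
- share of target in all that became target or over-reaction product, at the outlet or at the end, Sunday's

I work with the fraction left: if over-reaction product forms from target, as its lag behind target at the first eta reading suggests, the share asked for, the selectivity to target, is the fraction of all target ever made that still stands. In the theta run target stays nearly level from 1.33 h to 2.50 h, and over-reaction product gains 8.2 percentage points on a mean target of 11.2%. So I read 0.623 h⁻¹ as the loss constant, the over-reaction product gained per hour per unit of target standing.

With first-order loss, a steady tank keeps 1/(1 + loss constant × residence time) of what it makes, which for Sunday's tank is 28.6%. A flask making target at an even pace over 4.0 h keeps 36.8%, and earlier making keeps less. The eta run gains 5.9 points of target and over-reaction product in its first 0.333 h, but 8.5 points in its last 1.00 h, so its making slows, and I expect Monday's closed flask below that even-pace figure.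

The forecast gives 32.5% for Thursday's, 32.5% for Monday's, 33% (29% to 38%) for Friday's and 29.5% for Sunday's, with best none: “Dosing changes little if partner order is zero”.

Friday's dosed flask gives 37.9%, against 32.7% for Thursday's and 32.7% for Monday's, so the best is Friday's, clear by 5.2 points.

    catalyst intermediate B ⇌ catalyst intermediate C (K = 0.670, k = 0.190 s⁻¹)
    catalyst intermediate C ⇌ free catalyst + target (K = 0.0440 M, k = 0.410 s⁻¹)
    target → over-reaction product (k = 1.70 × 10⁻⁴ s⁻¹)
    coupling partner + catalyst intermediate A → catalyst intermediate B (k = 1.10 M⁻¹ s⁻¹)
    substrate + free catalyst ⇌ catalyst intermediate A (K = 620 M⁻¹, k = 0.330 M⁻¹ s⁻¹)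

Target's half-life by its loss to over-reaction product is 1.1 h, short against the 4.0 h. With 0.623 h⁻¹, Monday's flask stands 4.1 points below the even-pace 36.8%, so its making leans earlier than even, while Friday's flask stands 1.1 points above it, and I read no lean from that gap, since 0.623 h⁻¹ is itself a scattered reading. Put on Sunday's tank, 0.623 h⁻¹ gives 28.6%, and the tank stands at 29.0%.

(All runs are simulated from invented constants, noise included.)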